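**Retrosynthetic overview**
- The Z-p-coumarate is made last, by Still–Gennari olefination of a C19 phosphonoacetate; the 7α,8α,19-triol comes from LiAlH4 reduction of an 8α,17-epoxy-7α-ol C19 ester, itself made from an 8(17)-alkene by allylic oxidation and hydroxyl-directed epoxidation.
- The 13(16),14-diene is stored as a saturated 15,16-dichloride (from dihydroboration of β-farnesene) and released by double E2, so it cannot interfere with the radical cascade.
- Key disconnection: C4–C5 and C9–C10 in one operation. Trivalent manganese oxidises the nucleophilic β-keto ester carbon C4 to an electrophilic radical (an enolonium-type reversal of polarity), which bonds to the nucleophilic alkene carbon C5.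
- Ring A closes first, then ring B, in the same cascade; a recoverable 8-phenylmenthyl ester sets the absolute configuration at C4, C5, C9 and C10.
- The polyene comes from γ-alkylation of a 2-methylacetoacetate dianion with an allylic chloride made from β-farnesene.

Assumption: positions are given in labdane numbering, and C13, made racemic in step 1, is carried as an unresolved 1:1 epimer pair (no descriptor, "13ξ") until it becomes sp2 in step 9.

**Step 1**
Reactants: 1 (E)-β-farnesene [(6E)-7,11-dimethyl-3-methylidenedodeca-1,6,10-triene]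
Product: 3 (E)-2-(4,8-dimethylnona-3,7-dien-1-yl)butane-1,4-diol (racemic), via bis(9-BBN) adduct 2 (not isolated)
Conditions: 9-BBN (2.4 equiv), THF, 0 → 23 °C; then NaOH, H2O2, 0 → 40 °C
Reagents that add atoms: hydrogen peroxide, OO
Why: Brown hydroboration–oxidation, in which 9-BBN adds anti-Markovnikov to both termini of the 2-substituted 1,3-diene and leaves the two trisubstituted alkenes alone, so the diene is stored as a saturated 1,4-diol whose new CH centre (C13) is racemic and is erased in step 9.

**Step 2**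
Reactants: 3 (E)-2-(4,8-dimethylnona-3,7-dien-1-yl)butane-1,4-diol
Product: 4 (2E,6E)-10-(hydroxymethyl)-2,6-dimethyldodeca-2,6-diene-1,12-diol (racemic)
Conditions: SeO2 (0.3 equiv), t-BuOOH (3 equiv), CH2Cl2, 23 °C
Reagents that add atoms: selenium dioxide, O=[Se]=O; tert-butyl hydroperoxide, CC(C)(C)OO
Why: Catalytic SeO2 allylic oxidation (ene reaction, then 2,3-sigmatropic shift) hydroxylates the E-methyl group of the terminal trisubstituted alkene with retention of the E geometry, the internal alkene reacting more slowly and its products being removed by chromatography.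

**Step 3**
Reactants: 4 (2E,6E)-10-(hydroxymethyl)-2,6-dimethyldodeca-2,6-diene-1,12-diol
Product: 6 (2E,6E)-1,12-dichloro-10-(chloromethyl)-2,6-dimethyldodeca-2,6-diene (racemic), via tris(methanesulfonate) 5 (not isolated)
Conditions: MsCl (3.6 equiv), Et3N, CH2Cl2, −20 °C; then LiCl (10 equiv), DMF, 23 → 50 °C
Reagents that add atoms: lithium chloride, [Li+].[Cl-]; methanesulfonyl chloride, CS(=O)(=O)Cl
Why: Sulfonate formation followed by SN2 displacement with chloride converts all three hydroxyls without allylic transposition, giving one reactive allylic chloride and two inert primary alkyl chlorides that are the latent diene.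

**Step 4**
Reactants: 7 ethyl 2-methyl-3-oxobutanoate; 8 8-phenylmenthol [5-methyl-2-(2-phenylpropan-2-yl)cyclohexan-1-ol], enantiomer as required for step 6
Product: 9 8-phenylmenthyl 2-methyl-3-oxobutanoate (C2 epimers)
Conditions: DMAP (0.3 equiv), toluene, reflux, EtOH distilled off
Reagents that add atoms: none
Why: DMAP-catalysed transesterification of a β-keto ester (acylketene pathway) attaches the chiral auxiliary, and the epimeric α-carbon is of no consequence because it becomes planar in step 6.

**Step 5**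
Reactants: 9 8-phenylmenthyl 2-methyl-3-oxobutanoate; 6 (2E,6E)-1,12-dichloro-10-(chloromethyl)-2,6-dimethyldodeca-2,6-diene
Product: 11 8-phenylmenthyl (6E,10E)-16-chloro-14-(chloromethyl)-2,6,10-trimethyl-3-oxohexadeca-6,10-dienoate (C2 and C14 epimers), via sodium lithium dianion 10 (not isolated)
Conditions: NaH, THF, 0 °C; n-BuLi, −10 °C; then 6, −10 → 0 °C; aq NH4Cl
Reagents that add atoms: none
Why: Weiler dianion alkylation, in which the more basic γ-carbanion reacts first and SN2 attack on the primary allylic chloride is far faster than on the two alkyl chlorides, so the chain is joined at C1–C2 with both E alkenes intact.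

**Step 6 (key step)**
Reactants: 11 8-phenylmenthyl (6E,10E)-16-chloro-14-(chloromethyl)-2,6,10-trimethyl-3-oxohexadeca-6,10-dienoate
Product: 15 8-phenylmenthyl (13ξ)-15,16-dichloro-3-oxolabd-8(17)-en-19-oate, via C4 radical 12 (not isolated), via monocyclic C10 radical 13 (not isolated), via bicyclic C8 radical 14 (not isolated)
Conditions: Mn(OAc)3·2H2O (2.2 equiv), Cu(OAc)2·H2O (1 equiv), Yb(OTf)3 (1 equiv), CF3CH2OH–AcOH (4:1), degassed, −5 → 0 °C
Reagents that add atoms: none
Why: Snider-type oxidative free-radical polyene cyclisation, in which trivalent manganese oxidises the chelated enolate to the electrophilic C4 radical 12 (the normally nucleophilic α-carbon now bonds to the nucleophilic alkene carbon C5), two chair-like 6-endo closures of the E,E-polyene give the trans-decalin with 5α-H, 10β-CH3, 9β side chain, axial 4β-ester and equatorial 4α-CH3, the phenyl group of the Yb-chelated 8-phenylmenthyl ester (of the handedness required to give 15) shields one face of 12 and so fixes the absolute configuration, and divalent copper oxidises radical 14 (which has no alkene within reach) to the 8(17)-alkene, with the minor facial diastereomer and endocyclic alkene isomers removed by chromatography here or at 19.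

**Step 7**
Reactants: 15 8-phenylmenthyl (13ξ)-15,16-dichloro-3-oxolabd-8(17)-en-19-oate
Product: 17 8-phenylmenthyl (13ξ)-15,16-dichlorolabd-8(17)-en-19-oate, via tosylhydrazone 16 (not isolated)
Conditions: TsNHNH2, EtOH, 75 °C; evaporate; catecholborane, CHCl3, 0 → 23 °C; then NaOAc·3H2O, 60 °C
Reagents that add atoms: none
Why: Caglioti-type reductive deoxygenation in Kabalka's form, where catecholborane reduces the C=N bond and acetate-induced loss of sulfinate and N2 leaves C3 as CH2 under near-neutral conditions that spare the hindered ester, the exocyclic alkene and the chlorides, with no stereocentre touched.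

**Step 8**
Reactants: 17 8-phenylmenthyl (13ξ)-15,16-dichlorolabd-8(17)-en-19-oate
Product: 18 8-phenylmenthyl (13ξ)-15,16-dichloro-7α-hydroxylabd-8(17)-en-19-oate
Conditions: SeO2 (0.5 equiv), t-BuOOH (2 equiv), CH2Cl2, 23 °C
Reagents that add atoms: selenium dioxide, O=[Se]=O; tert-butyl hydroperoxide, CC(C)(C)OO
Why: SeO2 allylic oxidation of the exocyclic alkene, in which the ene step removes the axial 7α-hydrogen (CH2 is preferred over the tertiary C9–H) and the 2,3-shift returns the double bond to C8=C17 while delivering oxygen axially on the α-face, the usual outcome for labd-8(17)-enes.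

**Step 9**
Reactants: 18 8-phenylmenthyl (13ξ)-15,16-dichloro-7α-hydroxylabd-8(17)-en-19-oate
Product: 19 8-phenylmenthyl 7α-hydroxylabda-8(17),13(16),14-trien-19-oate
Conditions: KOt-Bu (5 equiv), THF–DMSO (4:1), 0 → 23 °C
Reagents that add atoms: none
Why: Double E2 dehydrochlorination, in which the C16 chloride has its only β-hydrogen on C13 and the C15 chloride only on C14, so the 13(16),14-diene forms with fixed regiochemistry and the racemic C13 centre disappears.

**Step 10**
Reactants: 19 8-phenylmenthyl 7α-hydroxylabda-8(17),13(16),14-trien-19-oate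
Product: 20 8-phenylmenthyl 8α,17-epoxy-7α-hydroxylabda-13(16),14-dien-19-oate
Conditions: VO(acac)2 (5 mol %), t-BuOOH (1.5 equiv), CH2Cl2, 0 → 23 °C
Reagents that add atoms: tert-butyl hydroperoxide, CC(C)(C)OO
Why: Sharpless hydroxyl-directed epoxidation, in which the vanadium alkoxide of the axial 7α-OH delivers oxygen to the same α-face of the exocyclic alkene (also the face away from the axial C10 methyl), setting the C8–O bond α and leaving the remote diene untouched.

**Step 11**
Reactants: 20 8-phenylmenthyl 8α,17-epoxy-7α-hydroxylabda-13(16),14-dien-19-oate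
Product: 21 labda-13(16),14-diene-7α,8α,19-triol
Conditions: LiAlH4 (5 equiv), THF, 0 °C → reflux; Fieser work-up (8 recovered)
Reagents that add atoms: none
Why: Hydride reduction, in which LiAlH4 opens the spiro-epoxide by SN2 attack at the primary C17 (the C8–O bond and its α configuration are retained and C17 becomes the 8β-methyl) and reduces the hindered ester to the C19 alcohol, releasing the auxiliary.

**Step 12**
Reactants: 21 labda-13(16),14-diene-7α,8α,19-triol; 22 [bis(2,2,2-trifluoroethoxy)phosphoryl]acetic acid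
Product: 23 7α,8α-dihydroxylabda-13(16),14-dien-19-yl [bis(2,2,2-trifluoroethoxy)phosphoryl]acetate
Conditions: DCC (1.2 equiv), DMAP (0.1 equiv), CH2Cl2, 0 → 23 °C
Reagents that add atoms: none
Why: Steglich esterification, in which the primary C19 hydroxyl, although neopentyl, is acylated much faster than the axial secondary 7α-OH next to a fully substituted carbon and the tertiary 8α-OH.

**Step 13**
Reactants: 23 7α,8α-dihydroxylabda-13(16),14-dien-19-yl [bis(2,2,2-trifluoroethoxy)phosphoryl]acetate; 24 4-(tert-butyldimethylsilyloxy)benzaldehyde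
Product: 26 7α,8α-dihydroxylabda-13(16),14-dien-19-yl (2Z)-3-(4-hydroxyphenyl)prop-2-enoate (target), via silyl ether 25 (not isolated)
Conditions: KN(SiMe3)2 (1.05 equiv), 18-crown-6 (5 equiv), THF, −78 °C, then 24; then Bu4NF–AcOH (1:1), 0 °C, dark
Reagents that add atoms: none
Why: Still–Gennari olefination, in which the electron-poor phosphonate with a dissociated potassium ion eliminates quickly from the kinetic adduct to give the Z-enoate with an aromatic aldehyde, only the phosphonate (far more acidic than the free alcohols) is deprotonated, and buffered fluoride then cleaves the aryl silyl ether without isomerising the Z-alkene.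

**Compound list**
1 | (E)-β-farnesene, (6E)-7,11-dimethyl-3-methylidenedodeca-1,6,10-triene | C=CC(=C)CC/C=C(\C)CCC=C(C)C | starting material
2 | 9,9'-[(E)-2-(4,8-dimethylnona-3,7-dien-1-yl)butane-1,4-diyl]bis(9-borabicyclo[3.3.1]nonane), racemic | B1(CCC(CB2C3CCCC2CCC3)CC/C=C(\C)CCC=C(C)C)C2CCCC1CCC2 | intermediate
3 | (E)-2-(4,8-dimethylnona-3,7-dien-1-yl)butane-1,4-diol, racemic | OCCC(CO)CC/C=C(\C)CCC=C(C)C | intermediate
4 | (2E,6E)-10-(hydroxymethyl)-2,6-dimethyldodeca-2,6-diene-1,12-diol, racemic | OCCC(CO)CC/C=C(\C)CC/C=C(\C)CO | intermediate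
5 | tris(methanesulfonate) of 4 | CS(=O)(=O)OCCC(COS(C)(=O)=O)CC/C=C(\C)CC/C=C(\C)COS(C)(=O)=O | intermediate
6 | (2E,6E)-1,12-dichloro-10-(chloromethyl)-2,6-dimethyldodeca-2,6-diene, racemic | ClCCC(CCl)CC/C=C(\C)CC/C=C(\C)CCl | intermediate
7 | ethyl 2-methyl-3-oxobutanoate | CCOC(=O)C(C)C(C)=O | starting material
8 | 8-phenylmenthol, 5-methyl-2-(2-phenylpropan-2-yl)cyclohexan-1-ol (one enantiomer, recovered in step 11; the SMILES omit the stereocentres of this auxiliary, here and in its esters) | OC1CC(C)CCC1C(C)(C)c1ccccc1 | starting material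
9 | 8-phenylmenthyl 2-methyl-3-oxobutanoate, C2 epimers | CC(=O)C(C)C(=O)OC1CC(C)CCC1C(C)(C)c1ccccc1 | intermediate
10 | sodium lithium 1,3-dianion of 9 | [Li+].[Na+].[CH2-]C(=O)[C-](C)C(=O)OC1CC(C)CCC1C(C)(C)c1ccccc1 | intermediate
11 | 8-phenylmenthyl (6E,10E)-16-chloro-14-(chloromethyl)-2,6,10-trimethyl-3-oxohexadeca-6,10-dienoate, C2 and C14 epimers | ClCCC(CCl)CC/C=C(\C)CC/C=C(\C)CCC(=O)C(C)C(=O)OC1CC(C)CCC1C(C)(C)c1ccccc1 | intermediate
12 | C4 radical of 11 (radical at the carbon between ketone and ester) | ClCCC(CCl)CC/C=C(\C)CC/C=C(\C)CCC(=O)[C](C)C(=O)OC1CC(C)CCC1C(C)(C)c1ccccc1 | intermediate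
13 | monocyclic C10 radical (ring A closed; 4α-CH3, 4β-ester, 5α-H) | ClCCC(CCl)CC/C=C(\C)CC[C@H]1[C@@](C)(C(=O)OC2CC(C)CCC2C(C)(C)c2ccccc2)C(=O)CC[C]1C | intermediate
14 | bicyclic C8 radical (trans-decalin; 5α-H, 9α-H, 10β-CH3) | ClCCC(CCl)CC[C@H]1[C](C)CC[C@H]2[C@@](C)(C(=O)OC3CC(C)CCC3C(C)(C)c3ccccc3)C(=O)CC[C@@]21C | intermediate
15 | 8-phenylmenthyl (13ξ)-15,16-dichloro-3-oxolabd-8(17)-en-19-oate (5α-H, 9α-H, 10β-CH3, 4α-CH3, 4β-ester) | ClCCC(CCl)CC[C@H]1C(=C)CC[C@H]2[C@@](C)(C(=O)OC3CC(C)CCC3C(C)(C)c3ccccc3)C(=O)CC[C@@]21C | intermediate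
16 | C3 tosylhydrazone of 15 | ClCCC(CCl)CC[C@H]1C(=C)CC[C@H]2[C@@](C)(C(=O)OC3CC(C)CCC3C(C)(C)c3ccccc3)C(=NNS(=O)(=O)c3ccc(C)cc3)CC[C@@]21C | intermediate
17 | 8-phenylmenthyl (13ξ)-15,16-dichlorolabd-8(17)-en-19-oate | ClCCC(CCl)CC[C@H]1C(=C)CC[C@H]2[C@@](C)(C(=O)OC3CC(C)CCC3C(C)(C)c3ccccc3)CCC[C@@]21C | intermediate
18 | 8-phenylmenthyl (13ξ)-15,16-dichloro-7α-hydroxylabd-8(17)-en-19-oate | ClCCC(CCl)CC[C@H]1C(=C)[C@H](O)C[C@H]2[C@@](C)(C(=O)OC3CC(C)CCC3C(C)(C)c3ccccc3)CCC[C@@]21C | intermediate
19 | 8-phenylmenthyl 7α-hydroxylabda-8(17),13(16),14-trien-19-oate | C=CC(=C)CC[C@H]1C(=C)[C@H](O)C[C@H]2[C@@](C)(C(=O)OC3CC(C)CCC3C(C)(C)c3ccccc3)CCC[C@@]21C | intermediate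
20 | 8-phenylmenthyl 8α,17-epoxy-7α-hydroxylabda-13(16),14-dien-19-oate | C=CC(=C)CC[C@H]1[C@]4(OC4)[C@H](O)C[C@H]2[C@@](C)(C(=O)OC3CC(C)CCC3C(C)(C)c3ccccc3)CCC[C@@]21C | intermediate
21 | labda-13(16),14-diene-7α,8α,19-triol (8β-CH3) | C=CC(=C)CC[C@H]1[C@](C)(O)[C@H](O)C[C@H]2[C@@](C)(CO)CCC[C@@]21C | intermediate
22 | [bis(2,2,2-trifluoroethoxy)phosphoryl]acetic acid | OC(=O)CP(=O)(OCC(F)(F)F)OCC(F)(F)F | starting material
23 | 7α,8α-dihydroxylabda-13(16),14-dien-19-yl [bis(2,2,2-trifluoroethoxy)phosphoryl]acetate | C=CC(=C)CC[C@H]1[C@](C)(O)[C@H](O)C[C@H]2[C@@](C)(COC(=O)CP(=O)(OCC(F)(F)F)OCC(F)(F)F)CCC[C@@]21C | intermediate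
24 | 4-(tert-butyldimethylsilyloxy)benzaldehyde | O=Cc1ccc(O[Si](C)(C)C(C)(C)C)cc1 | starting material
25 | 7α,8α-dihydroxylabda-13(16),14-dien-19-yl (2Z)-3-[4-(tert-butyldimethylsilyloxy)phenyl]prop-2-enoate | C=CC(=C)CC[C@H]1[C@](C)(O)[C@H](O)C[C@H]2[C@@](C)(COC(=O)/C=C\c3ccc(O[Si](C)(C)C(C)(C)C)cc3)CCC[C@@]21C | intermediate
26 | 7α,8α-dihydroxylabda-13(16),14-dien-19-yl (2Z)-3-(4-hydroxyphenyl)prop-2-enoate, CNP0254560.1 | C=CC(=C)CC[C@H]1[C@](C)(O)[C@H](O)C[C@H]2[C@@](C)(COC(=O)/C=C\c3ccc(O)cc3)CCC[C@@]21C | target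

**Step count and risks**
Total steps: 13. Longest linear sequence: 12 (steps 1–3 and 5–13; step 4 is the side branch).

The three steps most likely to fail:

Step 6 (the cascade). The manganese enolate of this hindered α-methyl keto ester may form slowly, face selectivity may be lower than for unsubstituted analogues, and termination may give alkene mixtures. The fallback sets out from 11: silylation (t-BuMe2SiOTf, Et3N, CH2Cl2) gives the tert-butyldimethylsilyl enol ether F1. Outer-sphere one-electron oxidation of this isolated enol silane with (NH4)2Ce(NO3)6 and NaHCO3 in MeCN, with Cu(OAc)2 present, generates the same electrophilic C4 radical without any metal enolate. The radical cyclises twice as before and divalent copper terminates it, so the route is rejoined at 15.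

Step 7 (deoxygenation at C3). The ketone sits next to a quaternary carbon carrying a bulky ester, so hydrazone formation may stall or the reduction may divert to an alkene. The fallback sets out from 15: NaBH4 in MeOH gives the 3-hydroxy ester F2 (mainly 3β). NaH, CS2 and MeI convert it into the S-methyl xanthate F3. Barton–McCombie reduction (Bu3SnH, AIBN, toluene, 90 °C) removes the oxygen, the primary chlorides reacting far more slowly than the thiocarbonyl, and the route is rejoined at 17.

Step 9 (double dehydrochlorination). tert-Butoxide may substitute at the unbranched C15 chloride or isomerise alkenes. The fallback sets out from 18: PhSeNa (from PhSeSePh and NaBH4, EtOH, 60 °C) displaces both chlorides to give the bis(phenylselenide) F4. NaIO4 oxidises it to the bis(selenoxide) F5, which undergoes two syn eliminations on warming with i-Pr2NH. Each selenoxide has β-hydrogens on one carbon only, so the regiochemistry is unchanged, no strong base is present, and the route is rejoined at 19.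

**Further compounds**
F1 | step 6 | 8-phenylmenthyl (6E,10E)-3-(tert-butyldimethylsilyloxy)-16-chloro-14-(chloromethyl)-2,6,10-trimethylhexadeca-2,6,10-trienoate (enol ether geometry undefined) | ClCCC(CCl)CC/C=C(\C)CC/C=C(\C)CCC(O[Si](C)(C)C(C)(C)C)=C(C)C(=O)OC1CC(C)CCC1C(C)(C)c1ccccc1
F2 | step 7 | 8-phenylmenthyl (13ξ)-15,16-dichloro-3-hydroxylabd-8(17)-en-19-oate | ClCCC(CCl)CC[C@H]1C(=C)CC[C@H]2[C@@](C)(C(=O)OC3CC(C)CCC3C(C)(C)c3ccccc3)C(O)CC[C@@]21C
F3 | step 7 | S-methyl xanthate of F2 | ClCCC(CCl)CC[C@H]1C(=C)CC[C@H]2[C@@](C)(C(=O)OC3CC(C)CCC3C(C)(C)c3ccccc3)C(OC(=S)SC)CC[C@@]21C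
F4 | step 9 | 8-phenylmenthyl (13ξ)-7α-hydroxy-15,16-bis(phenylselanyl)labd-8(17)-en-19-oate | c1ccc(cc1)[Se]CCC(C[Se]c1ccccc1)CC[C@H]1C(=C)[C@H](O)C[C@H]2[C@@](C)(C(=O)OC3CC(C)CCC3C(C)(C)c3ccccc3)CCC[C@@]21C
F5 | step 9 | 8-phenylmenthyl (13ξ)-7α-hydroxy-15,16-bis(phenylseleninyl)labd-8(17)-en-19-oate | O=[Se](c1ccccc1)CCC(C[Se](=O)c1ccccc1)CC[C@H]1C(=C)[C@H](O)C[C@H]2[C@@](C)(C(=O)OC3CC(C)CCC3C(C)(C)c3ccccc3)CCC[C@@]21C
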